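**Plan**
- Locants: ring O1, C2, C3, C4, C5. The benzylic CH2 on C3 is C6 and the carbinol carbon on C4 is C7. The target is 3R,4S,7S, with the two ring substituents cis.
- Retrosynthesis: the C7 silyl ether and the two phenol benzyl ethers come off first, then C6–aryl and C3–C4 are cut in one operation. After that come C4–I (from C4–OH), C5–O1 (terminal epoxide plus allyl alcohol) and C7–C4 (aldehyde plus vinyl Grignard).
- Enabling feature: C4, C5, O1, C2 and the olefin C3=C6 form a 3-oxa-5-hexenyl array. A radical at C4 therefore closes the only ring, the tetrahydrofuran, at C3 and leaves a primary radical at C6 for aryl–nickel.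
- Forward order: the open chain is assembled in five steps. The ring and the second aryl group arrive together in step 8, and two deprotections finish the route.
- Stereochemistry: C7 comes from a Sharpless kinetic resolution. The C4 centre of the iodide is erased. In the ring closure C4 is rebuilt under control of C7, and C3 under control of C4.

Key step: step 8

Remark: aldehyde 1 is taken as a catalogue compound; otherwise benzylation of isovanillin (BnBr, K2CO3) adds one step. The spatial arrangement at C7 never changes after step 2, although its CIP label switches between R and S as the neighbour priorities change.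

Step 1
Reactants: 1 3-(benzyloxy)-4-methoxybenzaldehyde; 2 vinylmagnesium bromide
Product: 3 rac-1-[3-(benzyloxy)-4-methoxyphenyl]prop-2-en-1-ol
Conditions: THF, −78 to 0 °C; aq. NH4Cl
Reagents that add atoms: none
Why: Grignard 1,2-addition of the vinyl nucleophile to the aromatic aldehyde forms the C7–C4 bond and gives C7 as a racemate, which is acceptable because the next step selects one enantiomer.

Step 2
Reactants: 3 rac-1-[3-(benzyloxy)-4-methoxyphenyl]prop-2-en-1-ol
Product: 4 (R)-[3-(benzyloxy)-4-methoxyphenyl][(2S)-oxiran-2-yl]methanol (erythro epoxy alcohol)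
Conditions: Ti(OiPr)4 (15 mol %), D-(−)-DIPT (18 mol %), tBuOOH (0.45 equiv), 4 Å MS, CH2Cl2, −20 °C
Reagents that add atoms: tert-butyl hydroperoxide, CC(C)(C)OO
Why: In this Sharpless kinetic resolution by asymmetric epoxidation, D-(−)-DIPT should epoxidise the (S)-carbinol much faster than its mirror image and on the face that gives the erythro epoxy alcohol, so C7 is fixed by the resolution (same spatial arrangement as 7S in the target, the label R coming only from changed priorities), C4 is set by the reagent, and substoichiometric tBuOOH keeps the slow enantiomer out of the product.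

Step 3
Reactants: 4 (R)-[3-(benzyloxy)-4-methoxyphenyl][(2S)-oxiran-2-yl]methanol
Product: 5 {(R)-[3-(benzyloxy)-4-methoxyphenyl][(2S)-oxiran-2-yl]methoxy}triisopropylsilane
Conditions: iPr3SiOTf, 2,6-lutidine, CH2Cl2, −78 to −20 °C
Reagents that add atoms: triisopropylsilyl triflate, CC(C)[Si](C(C)C)(C(C)C)OS(=O)(=O)C(F)(F)F
Why: Silyl triflate silylation under a non-nucleophilic base leaves the epoxide and C7 untouched, and the triisopropylsilyl group is chosen because it resists 1,2 O-to-O migration in step 4, shields the benzylic C7–O bond in step 9 and supplies the large group for facial control in step 8.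

Step 4
Reactants: 5 {(R)-[3-(benzyloxy)-4-methoxyphenyl][(2S)-oxiran-2-yl]methoxy}triisopropylsilane; 6 allyl alcohol
Product: 7 (1R,2S)-3-(allyloxy)-1-[3-(benzyloxy)-4-methoxyphenyl]-1-[(triisopropylsilyl)oxy]propan-2-ol
Conditions: NaH (0.3 equiv), allyl alcohol (solvent), 60 °C
Reagents that add atoms: none
Why: In this base-catalysed SN2 alcoholysis of a terminal epoxide, allyloxide attacks the unhindered C5, the C4–O bond is not broken so C4 keeps its configuration, and the protic medium with substoichiometric base keeps the C4 alkoxide short-lived.

Step 5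
Reactants: 7 (1R,2S)-3-(allyloxy)-1-[3-(benzyloxy)-4-methoxyphenyl]-1-[(triisopropylsilyl)oxy]propan-2-ol
Product: 8 [(1R,2R)-3-(allyloxy)-1-[3-(benzyloxy)-4-methoxyphenyl]-2-iodopropoxy]triisopropylsilane
Conditions: PPh3, imidazole, I2, toluene, 80 °C
Reagents that add atoms: iodine, II
Why: Appel-type iodination under Garegg–Samuelsson conditions converts C4–OH through its alkoxyphosphonium salt into the iodide with inversion in a non-ionising solvent, and any epimerisation by iodide exchange is harmless because C4 becomes a planar radical in step 8.

Step 6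
Reactants: 9 5-bromo-2-methoxyphenol
Product: 10 2-(benzyloxy)-4-bromo-1-methoxybenzene
Conditions: BnBr, K2CO3, DMF, rt
Reagents that add atoms: benzyl bromide, BrCc1ccccc1
Why: Williamson etherification of the phenoxide with benzyl bromide gives the same phenol protection as in 1.

Step 7
Reactants: 10 2-(benzyloxy)-4-bromo-1-methoxybenzene
Product: 12 [3-(benzyloxy)-4-methoxyphenyl]zinc bromide (titrated THF solution), via arylmagnesium bromide 11 (not isolated)
Conditions: Mg turnings, THF, 40 °C; decant; ZnBr2 (1.1 equiv), THF, 0 °C to rt
Reagents that add atoms: zinc bromide, Br[Zn]Br; magnesium, [Mg] (held only in 11)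
Why: Grignard formation by magnesium insertion followed by transmetalation to zinc gives the arylzinc halide free of zinc metal and of alkyl halide by-products, which could otherwise eliminate or compete with iodide 8.

Step 8
Reactants: 8 [(1R,2R)-3-(allyloxy)-1-[3-(benzyloxy)-4-methoxyphenyl]-2-iodopropoxy]triisopropylsilane; 12 [3-(benzyloxy)-4-methoxyphenyl]zinc bromide
Product: 13 {(S)-[3-(benzyloxy)-4-methoxyphenyl][(3S,4R)-4-[3-(benzyloxy)-4-methoxybenzyl]oxolan-3-yl]methoxy}triisopropylsilane (3,4-cis; route locants 3R,4S,7S)
Conditions: NiBr2·dme (10 mol %), 2,2':6',2''-terpyridine (12 mol %), 12 (2.5 equiv), THF/NMP, 0 °C to rt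
Reagents that add atoms: none
Why: Transmetalation of 12 to terpyridine-ligated nickel gives a monovalent aryl–nickel species that takes the iodine atom from 8, so the C4 configuration of 8 is erased in a planar secondary radical; the closest known reaction type is exactly this nickel/terpyridine cyclisation–Negishi arylation of alkene-tethered secondary alkyl halides with arylzinc reagents. The tetrahydrofuran ring closes by 5-exo-trig attack of C4 on C3 of the 3-oxa-5-hexenyl array (C3–C4 bond), and the primary C6 radical is captured by divalent aryl–nickel and leaves trivalent nickel by reductive elimination (C6–aryl bond). C3 is controlled by the chair-like transition state of 5-hexenyl radical closure (Beckwith model), in which the substituent on the radical carbon lies pseudo-equatorial and the 3,4-cis ring is preferred. C4 is controlled by C7 through a Felkin-type rotamer that places the bulky, polar C7–OSi(iPr)3 bond anti to the forming C3–C4 bond (also opposing the C5–O1 dipole), C7–H over the closing ring and the aryl group beside C4–H, which leads to the 4S,7S relation. The step needs ring closure to outrun capture of the C4 radical by nickel (otherwise direct arylation or β-alkoxide loss), which the fast oxygen-accelerated 5-exo closure and the low catalyst loading should secure, and it needs cis and facial selectivity, for which only a moderate bias is expected. The minor diastereomers should therefore be removed by chromatography at this stage.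

Step 9
Reactants: 13 {(S)-[3-(benzyloxy)-4-methoxyphenyl][(3S,4R)-4-[3-(benzyloxy)-4-methoxybenzyl]oxolan-3-yl]methoxy}triisopropylsilane
Product: 14 5-{[(3R,4S)-4-{(S)-(3-hydroxy-4-methoxyphenyl)[(triisopropylsilyl)oxy]methyl}oxolan-3-yl]methyl}-2-methoxyphenol
Conditions: H2 (1 atm), Pd/C (10 wt %), EtOAc, rt
Reagents that add atoms: none
Why: Catalytic hydrogenolysis should cleave the two aryl benzyl ethers quickly under neutral conditions in ethyl acetate, while the hindered silyl ether keeps the electron-rich benzylic C7–O bond from being hydrogenolysed and no stereocentre is touched.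

Step 10
Reactants: 14 5-{[(3R,4S)-4-{(S)-(3-hydroxy-4-methoxyphenyl)[(triisopropylsilyl)oxy]methyl}oxolan-3-yl]methyl}-2-methoxyphenol
Product: 15 (S)-(3-hydroxy-4-methoxyphenyl){(3S,4R)-4-[(3-hydroxy-4-methoxyphenyl)methyl]oxolan-3-yl}methanol (target CNP0108210.1)
Conditions: Bu4NF, AcOH (1:1), THF, rt to 40 °C
Reagents that add atoms: none
Why: Fluoride-induced desilylation driven by Si–F bond formation frees the C7 carbinol with retention, and the acetic acid buffer keeps the phenols protonated without supplying acid strong enough to ionise the p-methoxybenzylic position.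

**Compound list**
1 | 3-(benzyloxy)-4-methoxybenzaldehyde | COc1ccc(C=O)cc1OCc1ccccc1 | starting material
2 | vinylmagnesium bromide | C=C[Mg]Br | starting material
3 | rac-1-[3-(benzyloxy)-4-methoxyphenyl]prop-2-en-1-ol | C=CC(O)c1ccc(OC)c(OCc2ccccc2)c1 | intermediate
4 | (R)-[3-(benzyloxy)-4-methoxyphenyl][(2S)-oxiran-2-yl]methanol | C1O[C@@H]1[C@H](O)c2ccc(OC)c(OCc3ccccc3)c2 | intermediate
5 | {(R)-[3-(benzyloxy)-4-methoxyphenyl][(2S)-oxiran-2-yl]methoxy}triisopropylsilane | C1O[C@@H]1[C@H](O[Si](C(C)C)(C(C)C)C(C)C)c2ccc(OC)c(OCc3ccccc3)c2 | intermediate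
6 | allyl alcohol | C=CCO | starting material
7 | (1R,2S)-3-(allyloxy)-1-[3-(benzyloxy)-4-methoxyphenyl]-1-[(triisopropylsilyl)oxy]propan-2-ol | C=CCOC[C@H](O)[C@H](O[Si](C(C)C)(C(C)C)C(C)C)c1ccc(OC)c(OCc2ccccc2)c1 | intermediate
8 | [(1R,2R)-3-(allyloxy)-1-[3-(benzyloxy)-4-methoxyphenyl]-2-iodopropoxy]triisopropylsilane | C=CCOC[C@@H](I)[C@H](O[Si](C(C)C)(C(C)C)C(C)C)c1ccc(OC)c(OCc2ccccc2)c1 | intermediate
9 | 5-bromo-2-methoxyphenol | COc1ccc(Br)cc1O | starting material
10 | 2-(benzyloxy)-4-bromo-1-methoxybenzene | COc1ccc(Br)cc1OCc1ccccc1 | intermediate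
11 | [3-(benzyloxy)-4-methoxyphenyl]magnesium bromide | COc1ccc([Mg]Br)cc1OCc1ccccc1 | intermediate
12 | [3-(benzyloxy)-4-methoxyphenyl]zinc bromide | COc1ccc([Zn]Br)cc1OCc1ccccc1 | intermediate
13 | {(S)-[3-(benzyloxy)-4-methoxyphenyl][(3S,4R)-4-[3-(benzyloxy)-4-methoxybenzyl]oxolan-3-yl]methoxy}triisopropylsilane | COc1ccc(C[C@H]2COC[C@H]2[C@H](O[Si](C(C)C)(C(C)C)C(C)C)c2ccc(OC)c(OCc3ccccc3)c2)cc1OCc1ccccc1 | intermediate
14 | 5-{[(3R,4S)-4-{(S)-(3-hydroxy-4-methoxyphenyl)[(triisopropylsilyl)oxy]methyl}oxolan-3-yl]methyl}-2-methoxyphenol | COc1ccc(C[C@H]2COC[C@H]2[C@H](O[Si](C(C)C)(C(C)C)C(C)C)c2ccc(OC)c(O)c2)cc1O | intermediate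
15 | (S)-(3-hydroxy-4-methoxyphenyl){(3S,4R)-4-[(3-hydroxy-4-methoxyphenyl)methyl]oxolan-3-yl}methanol | COc1ccc(C[C@H]2COC[C@H]2[C@H](O)c2ccc(OC)c(O)c2)cc1O | target

Total step count: 10. Longest linear sequence: 8 steps (steps 1–5 and 8–10, from 1). The arylzinc branch (steps 6 and 7) joins at step 8.

**Steps most likely to fail**

1. **Step 8.**
   - At risk: weak facial discrimination at the planar C4 radical and erosion of the cis preference at room temperature. The C4 radical could also be captured by nickel before ring closure, which would lead to direct arylation or β-alkoxide elimination.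
   - Fallback: ring closure and arylation are separated, setting out from iodide 8. A triethylborane/air-initiated iodine-atom-transfer cyclisation (Et3B, air, toluene, −40 °C) would form the ring without any metal that can intercept C4, and at a temperature where the conformational preferences count for more.
   - This would give the cis 4-(iodomethyl)oxolane silyl ether F1, at which stage the diastereomers would be separated.
   - The primary iodide would then be coupled with arylzinc 12 in an ordinary nickel-catalysed Negishi reaction (NiBr2·dme, terpyridine, THF/NMP). This returns to the route at 13.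

2. **Step 5.**
   - At risk: slow substitution at the β-branched, doubly β-oxygenated C4. This would let E2 elimination towards the conjugated silyl enol ether, or participation and 1,2-shift of the electron-rich aryl group, take over.
   - Fallback: substitution at C4 is avoided and the same C4 radical is made by C–O homolysis, setting out from alcohol 7.
   - Oxalyl chloride followed by water would give the hydrogen oxalate F2. CsHCO3 converts this in the flask into its caesium salt F3.
   - Photoredox/nickel deoxygenative arylation with aryl bromide 10 would follow (Ir[dF(CF3)ppy]2(dtbbpy)PF6, NiBr2·dme, 4,4'-di-tert-butyl-2,2'-bipyridine, tetrahydropyran/DMSO, blue light, 70 °C). It would expel two molecules of carbon dioxide and let the C4 radical close 5-exo as in step 8. The C6 radical would then be arylated at nickel, which returns to the route at 13.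

3. **Step 2.**
   - At risk: an insufficient rate difference between the enantiomers would erode the enantiopurity of the epoxide. Titanium could also promote opening of the terminal epoxide during the long reaction time that a monosubstituted olefin needs.
   - Fallback: resolution and epoxidation are separated, setting out from racemate 3.
   - Lipase-catalysed acylation (Novozym 435, vinyl acetate, MTBE, 30 °C, run just past half conversion) should follow the Kazlauskas rule. It would convert the (R)-enantiomer into the (R)-acetate F5 and leave the (S)-allylic alcohol F4.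
   - Hydroxyl-directed epoxidation of F4 (VO(acac)2, tBuOOH, CH2Cl2, 0 °C) should then favour the erythro isomer. The minor threo epoxy alcohol F6 would be removed by chromatography, which returns to the route at 4.

**Further compounds**
F1 | step 8 | {(S)-[3-(benzyloxy)-4-methoxyphenyl][(3S,4R)-4-(iodomethyl)oxolan-3-yl]methoxy}triisopropylsilane | IC[C@H]1COC[C@H]1[C@H](O[Si](C(C)C)(C(C)C)C(C)C)c1ccc(OC)c(OCc2ccccc2)c1
F2 | step 5 | (1R,2S)-3-(allyloxy)-1-[3-(benzyloxy)-4-methoxyphenyl]-1-[(triisopropylsilyl)oxy]propan-2-yl hydrogen oxalate | C=CCOC[C@H](OC(=O)C(=O)O)[C@H](O[Si](C(C)C)(C(C)C)C(C)C)c1ccc(OC)c(OCc2ccccc2)c1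
F3 | step 5 | caesium salt of F2 | C=CCOC[C@H](OC(=O)C(=O)[O-])[C@H](O[Si](C(C)C)(C(C)C)C(C)C)c1ccc(OC)c(OCc2ccccc2)c1.[Cs+]
F4 | step 2 | (S)-1-[3-(benzyloxy)-4-methoxyphenyl]prop-2-en-1-ol | C=C[C@H](O)c1ccc(OC)c(OCc2ccccc2)c1
F5 | step 2 | (R)-1-[3-(benzyloxy)-4-methoxyphenyl]prop-2-en-1-yl acetate | C=C[C@@H](OC(C)=O)c1ccc(OC)c(OCc2ccccc2)c1
F6 | step 2 | (R)-[3-(benzyloxy)-4-methoxyphenyl][(2R)-oxiran-2-yl]methanol (threo) | C1O[C@H]1[C@H](O)c2ccc(OC)c(OCc3ccccc3)c2
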